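**Retrosynthetic overview**
- Target ⇐ C12 aldehyde-to-acid oxidation of a 15-O-(Z)-p-coumaroyl-α-costal; its C15–O bond ⇐ direct palladium-catalysed allylic C–H acyloxylation of α-costal with (Z)-p-coumaric acid (made from the trans acid by light).
- α-Costal ⇐ (+)-α-cyperone by reductive triflation (sets the trans ring fusion and fixes the 3-ene), SeO2 oxidation of the isopropenyl methyl, and triflate hydrogenolysis.
- (+)-α-Cyperone ⇐ (+)-dihydrocarvone + ethyl vinyl ketone by auxiliary-controlled Michael addition (sets C10) and aldol condensation.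
- Ring order: ring B comes ready-made from dihydrocarvone (C7 stereocentre); ring A is closed second by the aldol condensation; no further ring is formed.

Assumption: commercial (+)-dihydrocarvone is the usual mixture of C2 epimers (both 5R); C2 is erased in step 1, so it is used as bought. Eudesmane numbering (C1–C15) is used for positions.

**Step 1**
Reactants: 1 (+)-dihydrocarvone [(2R,5R)-2-methyl-5-(prop-1-en-2-yl)cyclohexan-1-one]; 2 (R)-(+)-1-phenylethylamine; 3 ethyl vinyl ketone
Product: 6 (2S,5R)-2-methyl-2-(3-oxopentyl)-5-(prop-1-en-2-yl)cyclohexan-1-one, via ketimine 4 (not isolated), via Michael-adduct ketimine 5 (not isolated)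
Conditions: 2, TsOH (cat.), toluene, reflux (Dean–Stark); 3, THF, 40 °C, 4 d; 10% aq AcOH, rt
Reagents that add atoms: water (O)
Why: Auxiliary-controlled deracemizing Michael addition (d'Angelo): the more substituted secondary enamine tautomer of 4 adds to 3 through a compact aza-ene-like transition state with internal N–H transfer on the face anti to the phenyl group of the (R)-auxiliary, which overrides the ring bias, puts the new chain trans to the isopropenyl group (methyl cis) and so sets the quaternary C10 as S in 6.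

**Step 2**
Reactants: 6 (2S,5R)-2-methyl-2-(3-oxopentyl)-5-(prop-1-en-2-yl)cyclohexan-1-one
Product: 8 (+)-α-cyperone [(4aS,7R)-1,4a-dimethyl-7-(prop-1-en-2-yl)-4,4a,5,6,7,8-hexahydronaphthalen-2(3H)-one], via ketol 7 (not isolated)
Conditions: NaOMe, MeOH, rt → 50 °C
Reagents that add atoms: none
Why: Intramolecular aldol condensation (second half of a Robinson annulation): the ethyl ketone enolate closes ring A on the ring ketone and the ketol dehydrates to the conjugated enone, with no stereocentre touched.

**Step 3**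
Reactants: 8 (+)-α-cyperone
Product: 10 (4aS,7R,8aR)-1,4a-dimethyl-7-(prop-1-en-2-yl)-3,4,4a,5,6,7,8,8a-octahydronaphthalen-2-yl trifluoromethanesulfonate (trans-fused; 5αH anti to the 10β-methyl), via lithium enolate 9 (not isolated)
Conditions: Li, NH3(l)/THF, t-BuOH (1 equiv), −78 °C; isoprene; evaporate NH3; PhNTf2, THF, 0 °C → rt
Reagents that add atoms: N-phenylbis(trifluoromethanesulfonimide) (O=S(=O)(N(c1ccccc1)S(=O)(=O)C(F)(F)F)C(F)(F)F); lithium ([Li])
Why: Dissolving-metal (Birch-type) enone reduction with regiospecific enolate trapping (reductive triflation): the β-carbanion at C5 is protonated axially, anti to the angular methyl, which sets the trans ring fusion (C5 R), and the 3-ene lithium enolate 9 (the only compound that holds the lithium) is O-sulfonylated to the triflate, while the isolated isopropenyl alkene is not reduced.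

**Step 4**
Reactants: 10 the enol triflate from step 3
Product: 12 (4aS,7R,8aR)-1,4a-dimethyl-7-(3-oxoprop-1-en-2-yl)-3,4,4a,5,6,7,8,8a-octahydronaphthalen-2-yl trifluoromethanesulfonate, via allylic alcohol 11 (not isolated)
Conditions: SeO2 (0.5 equiv), t-BuOOH, salicylic acid (cat.), CH2Cl2, rt; then MnO2, CH2Cl2, rt
Reagents that add atoms: tert-butyl hydroperoxide (CC(C)(C)OO); selenium dioxide (O=[Se]=O)
Why: SeO2 allylic oxidation (ene reaction then [2,3]-sigmatropic shift, the oxygen being delivered by selenium and replenished from the hydroperoxide) attacks only the 1,1-disubstituted isopropenyl alkene at its methyl group, because the triflyloxy-bearing alkene is too electron-poor, and MnO2 allylic oxidation then brings the alcohol and aldehyde mixture to the enal.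

**Step 5**
Reactants: 12 the C12 enal triflate from step 4
Product: 13 α-costal [2-[(2R,4aR,8aR)-4a,8-dimethyl-1,2,3,4,4a,5,6,8a-octahydronaphthalen-2-yl]prop-2-enal]
Conditions: Pd(OAc)2 (5 mol%), PPh3 (10 mol%), HCO2H, n-Bu3N, DMF, 60 °C
Reagents that add atoms: none
Why: Palladium-catalysed formate hydrogenolysis of a vinyl triflate (Cacchi reduction): oxidative addition to zerovalent palladium, formate exchange, loss of CO2 and C–H reductive elimination replace OTf by H with the alkene held at C3=C4, conditions under which conjugated carbonyl groups normally survive.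

**Step 6**
Reactants: 14 trans-p-coumaric acid [(2E)-3-(4-hydroxyphenyl)prop-2-enoic acid]
Product: 15 cis-p-coumaric acid [(2Z)-3-(4-hydroxyphenyl)prop-2-enoic acid]
Conditions: hν (300–320 nm), degassed MeOH, rt; silica gel chromatography in the dark
Reagents that add atoms: none
Why: Direct-excitation E→Z photoisomerization of a cinnamic acid: the more strongly absorbing E isomer is pumped through the twisted excited state to a photostationary mixture from which the Z acid is separated.

**Step 7**
Reactants: 13 α-costal; 15 cis-p-coumaric acid (1.5 equiv)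
Product: 16 [(4aR,7R,8aR)-4a-methyl-7-(3-oxoprop-1-en-2-yl)-3,4,4a,5,6,7,8,8a-octahydronaphthalen-1-yl]methyl (2Z)-3-(4-hydroxyphenyl)prop-2-enoate
Conditions: Pd(CH3CN)4(BF4)2 (10 mol%), DMSO (1.4 equiv), i-Pr2NEt (0.7 equiv), 2,6-dimethyl-1,4-benzoquinone (2 equiv), 4 Å MS, CH2Cl2, 40 °C, dark
Reagents that add atoms: none
Why: Proposed new method: intermolecular allylic C–H acyloxylation of a trisubstituted ring alkene at its methyl group with a complex Z-cinnamic acid, in which electrophilic sulfoxide-ligated divalent palladium binds the 3-ene, carboxylate-assisted cleavage of a C15–H bond (palladium toward the less substituted C3, hydrogen taken from the methyl on C4 rather than the hindered tertiary C5–H, as in stoichiometric η3-allyl formation from trisubstituted olefins) gives the C3–C4–C15 η3-allyl, and quinone-promoted C–O bond formation at the unhindered CH2 terminus forms the C15–O ester bond, restores the 3-ene and releases zerovalent palladium that the quinone reoxidizes, while the electron-poor enal and cinnamate alkenes and the un-ionized phenol stay out; the closest known reaction type is the palladium/sulfoxide/benzoquinone allylic C–H esterification of terminal alkenes with carboxylic acids (White-type), not yet shown for an allylic methyl on a trisubstituted endocyclic alkene.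

**Step 8**
Reactants: 16 the coumaroyloxy aldehyde from step 7
Product: 17 2-[(2R,4aR,8aR)-8-({[(2Z)-3-(4-hydroxyphenyl)prop-2-enoyl]oxy}methyl)-4a-methyl-1,2,3,4,4a,5,6,8a-octahydronaphthalen-2-yl]prop-2-enoic acid (CNP0183482.1)
Conditions: NaClO2, NaH2PO4, 2-methyl-2-butene (30 equiv), t-BuOH/THF/H2O, 0 °C, dark
Reagents that add atoms: sodium chlorite ([Na+].[O-]Cl=O)
Why: Pinnick (Lindgren–Kraus) oxidation: chlorous acid adds to the enal carbonyl and fragments to the acid, and the large excess of 2-methyl-2-butene scavenges HOCl so that the phenol, the ring alkene, the allylic ester and the Z-enoate are left alone and no stereocentre is touched.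

**Compound list**
1 | (+)-dihydrocarvone, (2R,5R)-2-methyl-5-(prop-1-en-2-yl)cyclohexan-1-one (sold with some 2S epimer) | CC(=C)[C@@H]1CC[C@@H](C)C(=O)C1 | starting material
2 | (R)-(+)-1-phenylethylamine | C[C@@H](N)c1ccccc1 | starting material
3 | ethyl vinyl ketone (pent-1-en-3-one) | CCC(=O)C=C | starting material
4 | ketimine of 1 and 2, (5R)-2-methyl-N-[(1R)-1-phenylethyl]-5-(prop-1-en-2-yl)cyclohexan-1-imine (C2 epimers; not isolated) | CC(=C)[C@@H]1CCC(C)C(=N[C@H](C)c2ccccc2)C1 | intermediate
5 | Michael-adduct ketimine, 1-[(1S,4R)-1-methyl-2-{[(1R)-1-phenylethyl]imino}-4-(prop-1-en-2-yl)cyclohexyl]pentan-3-one (not isolated) | CC(=C)[C@@H]1CC[C@@](C)(CCC(=O)CC)C(=N[C@H](C)c2ccccc2)C1 | intermediate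
6 | (2S,5R)-2-methyl-2-(3-oxopentyl)-5-(prop-1-en-2-yl)cyclohexan-1-one (methyl cis to isopropenyl) | CC(=C)[C@@H]1CC[C@@](C)(CCC(=O)CC)C(=O)C1 | intermediate
7 | ketol, (4aS,7R)-8a-hydroxy-1,4a-dimethyl-7-(prop-1-en-2-yl)octahydronaphthalen-2(1H)-one (epimers at C1 and C8a; not isolated) | CC(=C)[C@@H]1CC[C@@]2(C)CCC(=O)C(C)C2(O)C1 | intermediate
8 | (+)-α-cyperone, (4aS,7R)-1,4a-dimethyl-7-(prop-1-en-2-yl)-4,4a,5,6,7,8-hexahydronaphthalen-2(3H)-one | CC(=C)[C@@H]1CC[C@@]2(C)CCC(=O)C(C)=C2C1 | intermediate
9 | lithium (4aS,7R,8aR)-1,4a-dimethyl-7-(prop-1-en-2-yl)-3,4,4a,5,6,7,8,8a-octahydronaphthalen-2-olate (trans-fused; not isolated) | CC(=C)[C@@H]1CC[C@@]2(C)CCC(O[Li])=C(C)[C@@H]2C1 | intermediate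
10 | (4aS,7R,8aR)-1,4a-dimethyl-7-(prop-1-en-2-yl)-3,4,4a,5,6,7,8,8a-octahydronaphthalen-2-yl trifluoromethanesulfonate | CC(=C)[C@@H]1CC[C@@]2(C)CCC(OS(=O)(=O)C(F)(F)F)=C(C)[C@@H]2C1 | intermediate
11 | (4aS,7R,8aR)-7-(3-hydroxyprop-1-en-2-yl)-1,4a-dimethyl-3,4,4a,5,6,7,8,8a-octahydronaphthalen-2-yl trifluoromethanesulfonate (not isolated) | C=C(CO)[C@@H]1CC[C@@]2(C)CCC(OS(=O)(=O)C(F)(F)F)=C(C)[C@@H]2C1 | intermediate
12 | (4aS,7R,8aR)-1,4a-dimethyl-7-(3-oxoprop-1-en-2-yl)-3,4,4a,5,6,7,8,8a-octahydronaphthalen-2-yl trifluoromethanesulfonate | C=C(C=O)[C@@H]1CC[C@@]2(C)CCC(OS(=O)(=O)C(F)(F)F)=C(C)[C@@H]2C1 | intermediate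
13 | α-costal, 2-[(2R,4aR,8aR)-4a,8-dimethyl-1,2,3,4,4a,5,6,8a-octahydronaphthalen-2-yl]prop-2-enal | C=C(C=O)[C@@H]1CC[C@@]2(C)CCC=C(C)[C@@H]2C1 | intermediate
14 | trans-p-coumaric acid, (2E)-3-(4-hydroxyphenyl)prop-2-enoic acid | OC(=O)/C=C/c1ccc(O)cc1 | starting material
15 | cis-p-coumaric acid, (2Z)-3-(4-hydroxyphenyl)prop-2-enoic acid | OC(=O)/C=C\c1ccc(O)cc1 | intermediate
16 | [(4aR,7R,8aR)-4a-methyl-7-(3-oxoprop-1-en-2-yl)-3,4,4a,5,6,7,8,8a-octahydronaphthalen-1-yl]methyl (2Z)-3-(4-hydroxyphenyl)prop-2-enoate | C=C(C=O)[C@@H]1CC[C@@]2(C)CCC=C(COC(=O)/C=C\c3ccc(O)cc3)[C@@H]2C1 | intermediate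
17 | CNP0183482.1, 2-[(2R,4aR,8aR)-8-({[(2Z)-3-(4-hydroxyphenyl)prop-2-enoyl]oxy}methyl)-4a-methyl-1,2,3,4,4a,5,6,8a-octahydronaphthalen-2-yl]prop-2-enoic acid (eudesmane C5 R, C7 R, C10 R) | C=C(C(=O)O)[C@@H]1CC[C@@]2(C)CCC=C(COC(=O)/C=C\c3ccc(O)cc3)[C@@H]2C1 | target

**Step count and risks**
Total steps: 8. Longest linear sequence: 7 (steps 1, 2, 3, 4, 5, 7, 8); step 6 is the one-step side branch.

Three steps most likely to fail:

Step 7 (the proposed C–H acyloxylation): the trisubstituted alkene may be sluggish toward divalent palladium, and the Z-enoate may drift to E. Fallback with known chemistry, setting out from 13 and coming back at 16: SeO2 (cat.)/t-BuOOH in CH2Cl2 at 0 °C hydroxylates the C4 methyl of 13 by the ene/[2,3] sequence (the enal alkene is too electron-poor to react; methyl is preferred over the tertiary C5–H) to give 15-hydroxy-α-costal F1. A Mitsunobu esterification of F1 with 15 (PPh3, diisopropyl azodicarboxylate, THF, 0 °C, dark) then forms the same C15–O bond by carboxylate displacement at the primary allylic carbon, the carboxylic acid reacting in preference to the phenol, and gives 16.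

Step 5 (triflate hydrogenolysis beside an α-methylene aldehyde): the enal may suffer conjugate reduction, alkene migration by palladium hydride, or amine-induced oligomerization. Fallback setting out from 11 and coming back at 13: step 4 is run without the MnO2 finish and alcohol 11 is isolated (the minor enal 12 is separated). The triflate of 11 is hydrogenolysed under the step 5 conditions at the alcohol oxidation level to give α-costol F2, so that no enal meets the palladium hydride. MnO2 in CH2Cl2 then oxidizes F2 to 13.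

Step 8 (chlorite oxidation on a substrate with a free phenol, an electron-rich alkene and a Z-enoate): ring chlorination or Z/E drift may erode the last step. Fallback setting out from 13 and coming back at 17, with the acid made early and masked: Pinnick oxidation of the simple enal 13 (NaClO2, NaH2PO4, 2-methyl-2-butene) gives α-costic acid F3. DCC/DMAP esterification with 2-(trimethylsilyl)ethanol then gives 2-(trimethylsilyl)ethyl α-costate F4. SeO2 (cat.)/t-BuOOH hydroxylation of the C4 methyl gives 2-(trimethylsilyl)ethyl 15-hydroxy-α-costate F5. Mitsunobu esterification with 15 (PPh3, diisopropyl azodicarboxylate, THF, 0 °C, dark) gives the 2-(trimethylsilyl)ethyl ester of the target F6. Finally Bu4NF buffered with AcOH (THF, 0 °C) cleaves the silylethyl ester by fluoride-induced fragmentation and gives 17.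

**Further compounds**
F1 | step 7 | 15-hydroxy-α-costal, 2-[(2R,4aR,8aR)-8-(hydroxymethyl)-4a-methyl-1,2,3,4,4a,5,6,8a-octahydronaphthalen-2-yl]prop-2-enal | C=C(C=O)[C@@H]1CC[C@@]2(C)CCC=C(CO)[C@@H]2C1
F2 | step 5 | α-costol, 2-[(2R,4aR,8aR)-4a,8-dimethyl-1,2,3,4,4a,5,6,8a-octahydronaphthalen-2-yl]prop-2-en-1-ol | C=C(CO)[C@@H]1CC[C@@]2(C)CCC=C(C)[C@@H]2C1
F3 | step 8 | α-costic acid, 2-[(2R,4aR,8aR)-4a,8-dimethyl-1,2,3,4,4a,5,6,8a-octahydronaphthalen-2-yl]prop-2-enoic acid | C=C(C(=O)O)[C@@H]1CC[C@@]2(C)CCC=C(C)[C@@H]2C1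
F4 | step 8 | 2-(trimethylsilyl)ethyl 2-[(2R,4aR,8aR)-4a,8-dimethyl-1,2,3,4,4a,5,6,8a-octahydronaphthalen-2-yl]prop-2-enoate | C=C(C(=O)OCC[Si](C)(C)C)[C@@H]1CC[C@@]2(C)CCC=C(C)[C@@H]2C1
F5 | step 8 | 2-(trimethylsilyl)ethyl 2-[(2R,4aR,8aR)-8-(hydroxymethyl)-4a-methyl-1,2,3,4,4a,5,6,8a-octahydronaphthalen-2-yl]prop-2-enoate | C=C(C(=O)OCC[Si](C)(C)C)[C@@H]1CC[C@@]2(C)CCC=C(CO)[C@@H]2C1
F6 | step 8 | 2-(trimethylsilyl)ethyl 2-[(2R,4aR,8aR)-8-({[(2Z)-3-(4-hydroxyphenyl)prop-2-enoyl]oxy}methyl)-4a-methyl-1,2,3,4,4a,5,6,8a-octahydronaphthalen-2-yl]prop-2-enoate | C=C(C(=O)OCC[Si](C)(C)C)[C@@H]1CC[C@@]2(C)CCC=C(COC(=O)/C=C\c3ccc(O)cc3)[C@@H]2C1
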